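**Retrosynthetic overview**

1. Numbering: chain C1 (an isopropyl CH3) through C11 (C=O) to C23 (exocyclic =CH2); the 4-methylcyclohex-3-enyl ring sits on C22. C11–C12 is cut first (Grignard addition to a C11 aldehyde, then oxidation), giving a C1–C11 aldehyde and a C12–C23 bromide.
2. C1–C11: C4–C5 is cut (copper-catalysed coupling with isopentyl) back to a C5–C11 1,7-diol. The feature used is that C6 and C10 both carry CH3 in the same local sense and each has one further carbon beyond it (C5, C11), so C5–C11 has a C2 axis through C8 although the target descriptors read 6S,10R. Both C–CH3 bonds are therefore made at once by two-directional zirconium-catalysed methylalumination of 1,6-heptadiene.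
3. C12–C23: C19–C20 is cut (Negishi coupling) into a (Z)-alkenyl iodide (C12–C19) and a homoallylzinc reagent (C20–C23 plus ring). The 18Z alkene comes from syn carbocupration of propyne by the C12–C17 alkylcopper made from (R)-citronellol (source of C14); C20–C21 comes from lithiated (R)-limonene and formaldehyde.
4. Rings: none is formed in the route; the only ring and its stereocentre are carried in intact from (R)-limonene.

Key step: step 1

Remark 1: the antipode of bis(1-neomenthylindenyl)zirconium dichloride, (NMI)2ZrCl2, is defined here by its function (1-alkene to (R)-2-methylalkan-1-ol) and is taken to be the (−)-form; if the sense were the opposite in practice, the other antipode would be used.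
Remark 2: carbinol 29 is carried as a mixture of C11 epimers, both of which give the same ketone.

**Route**

Step 1
Reactants: 1 1,6-heptadiene; 2 trimethylaluminium
Product: 4 (2R,6R)-2,6-dimethylheptane-1,7-diol, via bis-alane 3 (not isolated)
Conditions: AlMe3 (6 equiv), (−)-(NMI)2ZrCl2 (8 mol %), ClCH2CH2Cl, 22 °C; then O2 (1 atm), 0 °C→rt; aq NaOH
Reagents that add atoms: dioxygen, O=O
Why: Proposed new method: a cationic methylzirconocene formed from (NMI)2ZrCl2 and AlMe3 should insert each vinyl group in a syn sense, with CH3 delivered to the internal carbon (C6, C10) and zirconium to the terminal one (C5, C11), after which alkyl exchange with AlMe3 passes the chain to aluminium and frees the catalyst, the closest known reaction type being the zirconium-catalysed asymmetric carboalumination (ZACA) of a single unfunctionalised 1-alkene with O2 oxidation of the C–Al bond, here asked to run at both ends of one 1,6-diene. No ring is closed: the step makes the C6–CH3 and C10–CH3 bonds and, through the C5–Al and C11–Al bonds, the two C–O bonds. Both new stereocentres (C6 and C10) are set by the chiral 1-neomenthylindenyl ligand sphere alone, the antipode that turns 1-alkenes into (R)-2-methylalkan-1-ols being chosen, because the achiral diene has no bias of its own and its two vinyl groups, three CH2 apart, should behave as independent 1-alkenes. The selectivity required is the same enantioface choice at both alkenes, which a single catalyst supplies, so that one wrong insertion leads to the meso diol (a diastereomer, to be removed by chromatography or selective enzymatic acylation) and the (2R,6R)-diol should emerge enantiomerically enriched beyond the level of one event. The second requirement is chemoselectivity for Zr-to-Al transfer over ring-closing insertion of the first alkylzirconium into the remaining vinyl group (a six-membered ring), which the large excess of AlMe3 in a chlorinated solvent should secure.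

Step 2
Reactants: 4 (2R,6R)-2,6-dimethylheptane-1,7-diol
Product: 5 (2R,6R)-7-hydroxy-2,6-dimethylheptyl 4-methylbenzenesulfonate
Conditions: TsCl (1.05 equiv), Ag2O (1.5 equiv), KI (0.2 equiv), CH2Cl2, 0 °C→rt
Reagents that add atoms: 4-methylbenzenesulfonyl chloride, Cc1ccc(cc1)S(Cl)(=O)=O
Why: Ag2O-mediated monosulfonylation of a symmetrical diol; the two hydroxyls are homotopic through the C2 axis at C8, so tosylation of either gives the same compound and only over-tosylation has to be held back, which one equivalent of TsCl under the Ag2O/KI protocol should do.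

Step 3
Reactants: 5 (2R,6R)-7-hydroxy-2,6-dimethylheptyl 4-methylbenzenesulfonate; 6 1-bromo-3-methylbutane
Product: 8 (2R,6S)-2,6,10-trimethylundecan-1-ol, via isopentylmagnesium bromide 7 (not isolated)
Conditions: 6, Mg, THF, rt→40 °C; then 5, Li2CuCl4 (5 mol %), THF, −78 °C→rt (3 equiv of 7)
Reagents that add atoms: none
Why: Copper-catalysed sp3–sp3 Grignard cross-coupling of a primary tosylate (Kochi/Fouquet–Schlosser type), in which the first equivalent of 7 only deprotonates the hydroxyl and the cuprate formed from the next displaces the tosylate at C5 by an SN2 path, forming C4–C5 without touching the C6 or C10 stereocentres (the C6 descriptor changes from R to S only because the priority order changes).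

Step 4
Reactants: 8 (2R,6S)-2,6,10-trimethylundecan-1-ol
Product: 9 (2R,6S)-2,6,10-trimethylundecanal
Conditions: Dess–Martin periodinane, NaHCO3, CH2Cl2, 0 °C→rt; used crude at once
Reagents that add atoms: none
Why: Dess–Martin oxidation of the primary alcohol under buffered, non-basic conditions should stop at the aldehyde and leave the enolisable C10 stereocentre intact, provided 9 is used without chromatography or storage.

Step 5
Reactants: 10 (R)-citronellol
Product: 11 tert-butyl{[(3R)-3,7-dimethyloct-6-en-1-yl]oxy}diphenylsilane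
Conditions: TBDPSCl, imidazole, DMF, rt
Reagents that add atoms: tert-butylchlorodiphenylsilane, CC(C)(C)[Si](Cl)(c1ccccc1)c1ccccc1
Why: Imidazole-promoted silylation masks the C12 hydroxyl as a silyl ether that should survive ozonolysis, Grignard formation, organocopper and organozinc chemistry and be removable with fluoride.

Step 6
Reactants: 11 tert-butyl{[(3R)-3,7-dimethyloct-6-en-1-yl]oxy}diphenylsilane
Product: 13 (4R)-6-[(tert-butyldiphenylsilyl)oxy]-4-methylhexan-1-ol, via silyloxy aldehyde 12 (not isolated)
Conditions: O3, CH2Cl2/MeOH (4:1), −78 °C; then NaBH4, −78 °C→rt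
Reagents that add atoms: ozone, [O-][O+]=O
Why: Ozonolysis with reductive NaBH4 work-up cleaves the only alkene, excising the isopropylidene carbon and leaving C17 as a primary alcohol, while the remote C14 stereocentre is untouched.

Step 7
Reactants: 13 (4R)-6-[(tert-butyldiphenylsilyl)oxy]-4-methylhexan-1-ol
Product: 14 {[(3R)-6-bromo-3-methylhexyl]oxy}(tert-butyl)diphenylsilane
Conditions: CBr4, PPh3, CH2Cl2, 0 °C
Reagents that add atoms: tetrabromomethane, BrC(Br)(Br)Br
Why: Appel bromination converts the primary alcohol into the bromide under neutral conditions that the silyl ether should tolerate.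

Step 8
Reactants: 14 {[(3R)-6-bromo-3-methylhexyl]oxy}(tert-butyl)diphenylsilane; 15 propyne
Product: 19 tert-butyl{[(3R,7Z)-8-iodo-3,7-dimethyloct-7-en-1-yl]oxy}diphenylsilane, via Grignard reagent 16 (not isolated), via alkylcopper 17 (not isolated), via alkenylcopper 18 (not isolated)
Conditions: Mg, Et2O, reflux; CuBr·SMe2 (1.0 equiv), Et2O/Me2S, −45 °C; propyne (excess), −25 °C; I2, −50 °C→0 °C
Reagents that add atoms: iodine, II
Why: Normant carbocupration, in which the alkylcopper from 16 should add syn across propyne with the alkyl group on the internal carbon (C18) and copper on the terminal one (C19), and iodinolysis of the alkenylcopper with retention should give the iodide with C17 and iodine cis, which fixes the 18Z geometry.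

Step 9
Reactants: 20 (R)-(+)-limonene
Product: 22 3-[(1R)-4-methylcyclohex-3-en-1-yl]but-3-en-1-ol, via 10-lithiolimonene 21 (not isolated)
Conditions: n-BuLi, TMEDA, limonene in excess, hexane, rt; then (CH2O)n, THF, −78 °C→rt
Reagents that add atoms: formaldehyde (as paraformaldehyde), C=O
Why: Allylic lithiation by n-BuLi·TMEDA should occur kinetically at the isopropenyl methyl group to give a 2-substituted allyllithium whose two termini are equivalent, and hydroxymethylation with formaldehyde then adds C20 without touching the ring stereocentre.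

Step 10
Reactants: 22 3-[(1R)-4-methylcyclohex-3-en-1-yl]but-3-en-1-ol
Product: 23 (4R)-4-(4-iodobut-1-en-2-yl)-1-methylcyclohex-1-ene
Conditions: I2, PPh3, imidazole, CH2Cl2, 0 °C→rt
Reagents that add atoms: iodine, II
Why: Appel-type iodination (PPh3/I2/imidazole) of the primary homoallylic alcohol proceeds under near-neutral conditions compatible with both alkenes.

Step 11
Reactants: 23 (4R)-4-(4-iodobut-1-en-2-yl)-1-methylcyclohex-1-ene; 19 tert-butyl{[(3R,7Z)-8-iodo-3,7-dimethyloct-7-en-1-yl]oxy}diphenylsilane
Product: 25 tert-butyl({(3R,7Z)-3,7-dimethyl-11-[(1R)-4-methylcyclohex-3-en-1-yl]dodeca-7,11-dien-1-yl}oxy)diphenylsilane, via homoallylzinc iodide 24 (not isolated)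
Conditions: 23, Zn dust (BrCH2CH2Br/TMSCl-activated), LiCl, THF, 40 °C; then 19, PdCl2(dppf) (5 mol %), THF, rt→45 °C
Reagents that add atoms: none
Why: Negishi sp3–sp2 cross-coupling, in which zinc insertion into the primary iodide gives a homoallylzinc reagent that should couple with the alkenyl iodide under palladium catalysis with retention of the Z geometry, the bidentate dppf ligand disfavouring β-hydride elimination, to form C19–C20.

Step 12
Reactants: 25 tert-butyl({(3R,7Z)-3,7-dimethyl-11-[(1R)-4-methylcyclohex-3-en-1-yl]dodeca-7,11-dien-1-yl}oxy)diphenylsilane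
Product: 26 (3R,7Z)-3,7-dimethyl-11-[(1R)-4-methylcyclohex-3-en-1-yl]dodeca-7,11-dien-1-ol
Conditions: TBAF, THF, rt
Reagents that add atoms: none
Why: Fluoride-mediated desilylation should free the C12 alcohol without affecting the three alkenes.

Step 13
Reactants: 26 (3R,7Z)-3,7-dimethyl-11-[(1R)-4-methylcyclohex-3-en-1-yl]dodeca-7,11-dien-1-ol
Product: 27 (4R)-4-[(5Z,10R)-12-bromo-6,10-dimethyldodeca-1,5-dien-2-yl]-1-methylcyclohex-1-ene
Conditions: CBr4, PPh3, CH2Cl2, 0 °C
Reagents that add atoms: tetrabromomethane, BrC(Br)(Br)Br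
Why: Appel bromination under neutral, acid-free conditions should give the primary bromide without protonating the acid-sensitive 1,1-disubstituted and trisubstituted alkenes.

Step 14
Reactants: 27 (4R)-4-[(5Z,10R)-12-bromo-6,10-dimethyldodeca-1,5-dien-2-yl]-1-methylcyclohex-1-ene; 9 (2R,6S)-2,6,10-trimethylundecanal
Product: 29 (6S,10R,11RS,14R,18Z)-2,6,10,14,18-pentamethyl-22-[(1R)-4-methylcyclohex-3-en-1-yl]tricosa-18,22-dien-11-ol, via Grignard reagent 28 (not isolated)
Conditions: 27, Mg, THF, 40 °C; then 9, THF, −78 °C→0 °C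
Reagents that add atoms: none
Why: Grignard addition, in which the primary alkylmagnesium bromide should add to the aldehyde at low temperature faster than it enolises it, forming C11–C12; the new carbinol centre C11 forms as a mixture of epimers that is of no consequence because it is oxidised in the next step.

Step 15
Reactants: 29 (6S,10R,11RS,14R,18Z)-2,6,10,14,18-pentamethyl-22-[(1R)-4-methylcyclohex-3-en-1-yl]tricosa-18,22-dien-11-ol
Product: 30 (6S,10R,14R,18Z)-2,6,10,14,18-pentamethyl-22-[(1R)-4-methylcyclohex-3-en-1-yl]tricosa-18,22-dien-11-one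
Conditions: Dess–Martin periodinane, NaHCO3, CH2Cl2, 0 °C→rt
Reagents that add atoms: none
Why: Dess–Martin oxidation of the secondary alcohol under buffered conditions should give the ketone without epimerising C10 or isomerising the alkenes.

**Compound list**

1 | 1,6-heptadiene | C=CCCCC=C | starting material
2 | trimethylaluminium | C[Al](C)C | starting material
3 | [(2R,6R)-2,6-dimethylheptane-1,7-diyl]bis(dimethylalane) | C[Al](C)C[C@H](C)CCC[C@@H](C)C[Al](C)C | intermediate
4 | (2R,6R)-2,6-dimethylheptane-1,7-diol | OC[C@H](C)CCC[C@@H](C)CO | intermediate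
5 | (2R,6R)-7-hydroxy-2,6-dimethylheptyl 4-methylbenzenesulfonate | OC[C@H](C)CCC[C@@H](C)COS(=O)(=O)c1ccc(C)cc1 | intermediate
6 | 1-bromo-3-methylbutane | CC(C)CCBr | starting material
7 | (3-methylbutyl)magnesium bromide | CC(C)CC[Mg]Br | intermediate
8 | (2R,6S)-2,6,10-trimethylundecan-1-ol | OC[C@H](C)CCC[C@@H](C)CCCC(C)C | intermediate
9 | (2R,6S)-2,6,10-trimethylundecanal | O=C[C@H](C)CCC[C@@H](C)CCCC(C)C | intermediate
10 | (R)-citronellol | C[C@H](CCC=C(C)C)CCO | starting material
11 | tert-butyl{[(3R)-3,7-dimethyloct-6-en-1-yl]oxy}diphenylsilane | C[C@H](CCC=C(C)C)CCO[Si](c1ccccc1)(c1ccccc1)C(C)(C)C | intermediate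
12 | (4R)-6-[(tert-butyldiphenylsilyl)oxy]-4-methylhexanal | C[C@H](CCC=O)CCO[Si](c1ccccc1)(c1ccccc1)C(C)(C)C | intermediate
13 | (4R)-6-[(tert-butyldiphenylsilyl)oxy]-4-methylhexan-1-ol | C[C@H](CCCO)CCO[Si](c1ccccc1)(c1ccccc1)C(C)(C)C | intermediate
14 | {[(3R)-6-bromo-3-methylhexyl]oxy}(tert-butyl)diphenylsilane | C[C@H](CCCBr)CCO[Si](c1ccccc1)(c1ccccc1)C(C)(C)C | intermediate
15 | propyne | CC#C | starting material
16 | {(4R)-6-[(tert-butyldiphenylsilyl)oxy]-4-methylhexyl}magnesium bromide | C[C@H](CCC[Mg]Br)CCO[Si](c1ccccc1)(c1ccccc1)C(C)(C)C | intermediate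
17 | {(4R)-6-[(tert-butyldiphenylsilyl)oxy]-4-methylhexyl}copper (MgBr2 complex) | C[C@H](CCC[Cu])CCO[Si](c1ccccc1)(c1ccccc1)C(C)(C)C | intermediate
18 | {(1Z,6R)-8-[(tert-butyldiphenylsilyl)oxy]-2,6-dimethyloct-1-en-1-yl}copper | C[C@H](CCC/C(C)=C\[Cu])CCO[Si](c1ccccc1)(c1ccccc1)C(C)(C)C | intermediate
19 | tert-butyl{[(3R,7Z)-8-iodo-3,7-dimethyloct-7-en-1-yl]oxy}diphenylsilane | C[C@H](CCC/C(C)=C\I)CCO[Si](c1ccccc1)(c1ccccc1)C(C)(C)C | intermediate
20 | (R)-(+)-limonene | C=C(C)[C@H]1CC=C(C)CC1 | starting material
21 | {2-[(1R)-4-methylcyclohex-3-en-1-yl]prop-2-en-1-yl}lithium (10-lithiolimonene) | [Li]CC(=C)[C@H]1CC=C(C)CC1 | intermediate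
22 | 3-[(1R)-4-methylcyclohex-3-en-1-yl]but-3-en-1-ol | C=C(CCO)[C@H]1CC=C(C)CC1 | intermediate
23 | (4R)-4-(4-iodobut-1-en-2-yl)-1-methylcyclohex-1-ene | C=C(CCI)[C@H]1CC=C(C)CC1 | intermediate
24 | {3-[(1R)-4-methylcyclohex-3-en-1-yl]but-3-en-1-yl}zinc iodide | C=C(CC[Zn]I)[C@H]1CC=C(C)CC1 | intermediate
25 | tert-butyl({(3R,7Z)-3,7-dimethyl-11-[(1R)-4-methylcyclohex-3-en-1-yl]dodeca-7,11-dien-1-yl}oxy)diphenylsilane | C=C(CC/C=C(/C)CCC[C@@H](C)CCO[Si](c1ccccc1)(c1ccccc1)C(C)(C)C)[C@H]1CC=C(C)CC1 | intermediate
26 | (3R,7Z)-3,7-dimethyl-11-[(1R)-4-methylcyclohex-3-en-1-yl]dodeca-7,11-dien-1-ol | C=C(CC/C=C(/C)CCC[C@@H](C)CCO)[C@H]1CC=C(C)CC1 | intermediate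
27 | (4R)-4-[(5Z,10R)-12-bromo-6,10-dimethyldodeca-1,5-dien-2-yl]-1-methylcyclohex-1-ene | C=C(CC/C=C(/C)CCC[C@@H](C)CCBr)[C@H]1CC=C(C)CC1 | intermediate
28 | {(3R,7Z)-3,7-dimethyl-11-[(1R)-4-methylcyclohex-3-en-1-yl]dodeca-7,11-dien-1-yl}magnesium bromide | C=C(CC/C=C(/C)CCC[C@@H](C)CC[Mg]Br)[C@H]1CC=C(C)CC1 | intermediate
29 | (6S,10R,11RS,14R,18Z)-2,6,10,14,18-pentamethyl-22-[(1R)-4-methylcyclohex-3-en-1-yl]tricosa-18,22-dien-11-ol | C=C(CC/C=C(/C)CCC[C@@H](C)CCC(O)[C@H](C)CCC[C@@H](C)CCCC(C)C)[C@H]1CC=C(C)CC1 | intermediate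
30 | (6S,10R,14R,18Z)-2,6,10,14,18-pentamethyl-22-[(1R)-4-methylcyclohex-3-en-1-yl]tricosa-18,22-dien-11-one | C=C(CC/C=C(/C)CCC[C@@H](C)CCC(=O)[C@H](C)CCC[C@@H](C)CCCC(C)C)[C@H]1CC=C(C)CC1 | target

**Step count and risks**

Total step count: 15. Longest linear sequence: 9 steps (from (R)-citronellol 10: steps 5, 6, 7, 8, 11, 12, 13, 14, 15).

Steps most likely to fail:

1. Step 1 (two-directional methylalumination). The first alkylzirconium may insert into the second vinyl group and close a six-membered ring before it is passed to aluminium. The second addition may stall at the mono-adduct, β-hydride transfer may give hydrometalation, or enantioface selectivity may be low enough that the meso diol dominates and cannot be removed cleanly. Fallback with known chemistry (one carboalumination per isolated 1-alkene), setting out from 6 and returning at 8: isopentylmagnesium bromide 7 is allylated with allyl bromide (THF, 0 °C) to give 6-methylhept-1-ene F1. Carboalumination of this simple 1-alkene with AlMe3 and the (S)-selective antipode of (NMI)2ZrCl2, then O2, should give (2S)-2,6-dimethylheptan-1-ol F2, whose purity can be raised by selective enzymatic acylation. Tosylation (TsCl, pyridine) gives (2S)-2,6-dimethylheptyl 4-methylbenzenesulfonate F3. Li2CuCl4-catalysed coupling with but-3-enylmagnesium bromide gives (6S)-6,10-dimethylundec-1-ene F4. A second carboalumination of this 1-alkene with the (R)-selective antipode, then O2, should deliver alcohol 8, replacing steps 1–3.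

2. Step 8 (carbocupration of propyne and iodination). The alkylcopper may decompose thermally (β-hydride loss, homocoupling) before it adds, addition to propyne may be incomplete or accompanied by propyne metalation, and geometry may be eroded if the alkenylcopper warms before iodinolysis. Fallback, setting out from 14 and returning at 25 (it replaces steps 8, 10 and 11 and uses 21 from step 9 without the formaldehyde quench): displacement of bromide 14 with LiC≡CH·H2NCH2CH2NH2 in DMSO gives tert-butyl{[(3R)-3-methyloct-7-yn-1-yl]oxy}diphenylsilane F5. Deprotonation with n-BuLi and trapping with ClCO2Me gives methyl (7R)-9-[(tert-butyldiphenylsilyl)oxy]-7-methylnon-2-ynoate F6. Syn conjugate addition of Me2CuLi at −78 °C with cold protonation should give methyl (2Z,7R)-9-[(tert-butyldiphenylsilyl)oxy]-3,7-dimethylnon-2-enoate F7, in which the C17 chain and the ester carbon (C20) are cis. Reduction with i-Bu2AlH gives (2Z,7R)-9-[(tert-butyldiphenylsilyl)oxy]-3,7-dimethylnon-2-en-1-ol F8, and MsCl/Et3N followed by LiCl gives tert-butyl{[(3R,7Z)-9-chloro-3,7-dimethylnon-7-en-1-yl]oxy}diphenylsilane F9. Alkylation of 10-lithiolimonene 21 with this primary allylic chloride (THF, −78 °C) forms C20–C21 and gives 25.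

3. Step 14 (fragment union). The basic Grignard reagent may enolise the α-branched aldehyde instead of adding, which returns aldehyde and epimerises C10. Wurtz coupling may consume the bromide during magnesium insertion, and β-hydride transfer may reduce the aldehyde. Fallback by umpolung (Corey–Seebach), setting out from 9 and 27 and returning at 30: aldehyde 9 is converted with propane-1,3-dithiol and BF3·OEt2 (CH2Cl2, −20 °C) into 2-[(2R,6S)-6,10-dimethylundecan-2-yl]-1,3-dithiane F10, in which C10 is no longer enolisable. Lithiation (n-BuLi, THF/HMPA, −30 °C) and alkylation with bromide 27 gives 2-[(2R,6S)-6,10-dimethylundecan-2-yl]-2-{(3R,7Z)-3,7-dimethyl-11-[(1R)-4-methylcyclohex-3-en-1-yl]dodeca-7,11-dien-1-yl}-1,3-dithiane F11. Alkylative hydrolysis (MeI, CaCO3, MeCN/H2O, 45 °C), which leaves the alkenes alone, should release ketone 30 directly, replacing steps 14 and 15.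

**Further compounds**

F1 | step 1 | 6-methylhept-1-ene | C=CCCCC(C)C
F2 | step 1 | (2S)-2,6-dimethylheptan-1-ol | OC[C@@H](C)CCCC(C)C
F3 | step 1 | (2S)-2,6-dimethylheptyl 4-methylbenzenesulfonate | Cc1ccc(cc1)S(=O)(=O)OC[C@@H](C)CCCC(C)C
F4 | step 1 | (6S)-6,10-dimethylundec-1-ene | C=CCCC[C@@H](C)CCCC(C)C
F5 | step 8 | tert-butyl{[(3R)-3-methyloct-7-yn-1-yl]oxy}diphenylsilane | C[C@H](CCCC#C)CCO[Si](c1ccccc1)(c1ccccc1)C(C)(C)C
F6 | step 8 | methyl (7R)-9-[(tert-butyldiphenylsilyl)oxy]-7-methylnon-2-ynoate | C[C@H](CCCC#CC(=O)OC)CCO[Si](c1ccccc1)(c1ccccc1)C(C)(C)C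
F7 | step 8 | methyl (2Z,7R)-9-[(tert-butyldiphenylsilyl)oxy]-3,7-dimethylnon-2-enoate | C[C@H](CCC/C(C)=C\C(=O)OC)CCO[Si](c1ccccc1)(c1ccccc1)C(C)(C)C
F8 | step 8 | (2Z,7R)-9-[(tert-butyldiphenylsilyl)oxy]-3,7-dimethylnon-2-en-1-ol | C[C@H](CCC/C(C)=C\CO)CCO[Si](c1ccccc1)(c1ccccc1)C(C)(C)C
F9 | step 8 | tert-butyl{[(3R,7Z)-9-chloro-3,7-dimethylnon-7-en-1-yl]oxy}diphenylsilane | C[C@H](CCC/C(C)=C\CCl)CCO[Si](c1ccccc1)(c1ccccc1)C(C)(C)C
F10 | step 14 | 2-[(2R,6S)-6,10-dimethylundecan-2-yl]-1,3-dithiane | S1CCCSC1[C@H](C)CCC[C@@H](C)CCCC(C)C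
F11 | step 14 | 2-[(2R,6S)-6,10-dimethylundecan-2-yl]-2-{(3R,7Z)-3,7-dimethyl-11-[(1R)-4-methylcyclohex-3-en-1-yl]dodeca-7,11-dien-1-yl}-1,3-dithiane | C=C(CC/C=C(/C)CCC[C@@H](C)CCC1(SCCCS1)[C@H](C)CCC[C@@H](C)CCCC(C)C)[C@H]1CC=C(C)CC1
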